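## The problem

The target **24** is a labdane. It has a trans-fused decalin (ring A: C1–C5 and C10; ring B: C5–C10) with a gem-dimethyl group at C4 and an angular methyl at C10. C9 carries a two-carbon tether (C11–C12) to the α-carbon C13 of a butenolide (C13=C14, C15H2–O, C16=O).

Ring B holds four of the five stereocentres: C5 (H α), C6 (acetoxy α, equatorial), C8 (methyl α, equatorial; H β) and C9 (hydroxyl α, axial; tether β). C10 (methyl β) is the fifth. C5 and C10 form the frame and must be set in the absolute sense. Once they exist, the axial methyl groups on C10 and on the β face of C4 close the β face of ring B, so reagents reach C6 and C9 from the α face. The equatorial positions of the C8 methyl and the C6 oxygen are the thermodynamic ones.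

Three groups are fragile and should appear late. The tertiary alcohol at C9, next to quaternary C10, ionises in acid (dehydration, methyl shift). The butenolide does not survive strong base, hydride or dissolving metal. The acetate does not survive hydride or electron-transfer reduction.

A carbon–carbon bond to C9 is hard to make once the ring exists, so C11 should sit on C9 before ring B closes. Two features make the plan possible. First, rings A and B (C4 gem-dimethyl, C10 methyl, trans C5–C10 fusion) are the chair–chair fold of a geranyl-derived triene. Second, the oxygens at C6 and C9 are 1,4-related on one face, which is what dioxygen gives when added across a C6=C7–C8=C9 diene. The second feature requires the cyclisation to leave its alkene at C8=C9 and nowhere else, which a silyl group on C9 can enforce.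

## Retrosynthesis

**24 from 23.** The ester C–O bond at C6 is cut last. An acetate would not survive the reduction that sets C6 and C8, and it would be exposed to the lactone enolate. In diol **23** the secondary equatorial hydroxyl and the hindered tertiary one differ enough that no protecting group is needed. The forward step must leave the butenolide and the C9 alcohol untouched.

**23 from 17 and 19.** The C12–C13 bond is cut, and the C13=C14 double bond is traced to a sulfoxide on C13. Bonding C12 to a lactone enolate is preferred over a furan oxidised later (two regioisomeric butenolides) and over an aldol–dehydration at C12 (exocyclic alkene). The sulfur substituent softens the enolate and later places the double bond. This divides the molecule into primary iodide **17** and the lactone **19**, made in one step from bromolactone **18**. The forward steps need C-alkylation beside two free hydroxyls (enolate **20** to **21**) and elimination of sulfoxide **22** toward the ring.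

**17 from 16.** The C12–I bond is traced to the primary alcohol of triol **16**. The three hydroxyls differ by substitution (primary, hindered secondary, tertiary), so one selective step replaces a protect–deprotect sequence. The forward reaction must iodinate the primary position only.

**16 from 15.** The C8–H and C6–H bonds are cut together. Catalytic hydrogenation of the 9α-hydroxy-7-en-6-one **15** would deliver hydrogen to C8 from the open α face (axial methyl), and hydride would attack C6 from the α face (axial alcohol). Only a thermodynamically controlled electron-transfer reduction gives both centres correctly. It also removes the pivalate, which is accepted and used. **15** has two stereocentres fewer than **16**.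

**15 from 13.** Both ring B C–O bonds are cut at once. C6–O and C9–O come from dioxygen added across the 6,8-diene **13** as endoperoxide **14**. Base opens **14** in one direction only, because C6 carries the only hydrogen on a peroxide-bearing carbon. Compared with separate oxidations at C6 and C9, this is a single operation with a fixed 1,4 relationship and facial control by the frame. **13** has no ring oxygen and only the two frame stereocentres. The forward step requires cycloaddition from the α face to outrun ene reactions.

**13 from 9.** The diene is traced to the single alkene of **9**: oxidation of C7 (enone **10**), kinetic enolisation toward C6 trapped as triflate **12** (via **11**), and replacement of the triflate by hydrogen. Direct dehydrogenation or bromination–elimination would not hold the diene inside ring B. The forward steps need C7 rather than C11 or C17 oxidation, and α′ rather than γ deprotonation.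

**9 from 8.** The C4–C5 and C9–C10 bonds are cut, opening both rings to the acyclic triene **8**. This removes both rings and both frame stereocentres in one step. Ordinary proton-terminated cyclisations give mixtures of alkene isomers at C8; a trimethylsilyl group on C9 turns C9 into the attacking carbon and leaves the alkene at C8=C9 only. Silicon must be cis to C7 so that the C–Si bond is axial in the chair-like closure of ring B. The pivalate is chosen because its carbonyl oxygen cannot close a five-membered ether onto C8 and because it has no acidic hydrogen for step 6. The forward reaction needs an enantioselective initiating protonation at the terminal alkene.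

**8 from 4 and 5.** Ester **8** comes from alcohol **7**. In **7** the C8–CH3 and C9–C11 bonds are cut across the alkyne of **4**: syn addition of methyl and a hydroxyethyl arm. Methylmagnesiation is chosen over methylalumination because the alkenylmagnesium **6** opens ethylene oxide **5** under CuI catalysis, whereas the aluminium analogue is less nucleophilic and needs separate activation. The forward step must add syn and be trapped before **6** isomerises.

**4 from 1 and 2.** The C6–C7 bond is cut between the propargylic carbon of 1-(trimethylsilyl)propyne **1** (as its lithio derivative **3**) and geranyl bromide **2**. Both are commercial and the (E)-alkene of **2** becomes the trans ring fusion.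

## Roads not taken

**Alternative 1:** The C9–O bond is cut together with C8–H. A carboxylic acid tethered to C9 delivers the tertiary oxygen: strong acid protonates C8 of 6α-acetoxy-14,15-dinorlabd-8-en-16-oic acid A2, and the carboxyl group captures the C9 cation to give the spiro δ-lactone 6α-acetoxy-14,15-dinorlabdan-16,9α-olide A1.
- Merits: the trans-diaxial H/O pattern at C8/C9 arises in one redox-neutral step, the lactone carbonyl is already C16 of the butenolide, and the tertiary alcohol stays masked. In this respect it is better than the chosen plan, which spends an oxidation, a triflation, two reductions and a photooxygenation on the same two centres.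
- Weak points: the cation at C9 sits next to quaternary C10, so methyl migration and proton loss compete. Nothing forces protonation of C8 from the β face. The 6α-acetate must be installed beforehand on an 8-ene whose only activated ring position is C7, and it then sits in strong acid. Further steps are needed to add C14–C15 to the lactone and translactonise. A2 also still needs the decalin, so this road replaces the oxygenation tactics, not the ring construction.
- Comparison: against its shorter handling of C8/C9, the chosen plan brings both ring B oxygens from one reagent under facial control of the frame, and generates no cation beside C10 after the rings exist.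

**Alternative 2:** The C1–C10 and C4–C5 bonds are cut. Ring A is added by [4+2] cycloaddition of 2-(tert-butyldimethylsilyloxy)-4-methylpenta-1,3-diene A5 to a methyl-bearing double bond of 2,6-dimethyl-1,4-benzoquinone A4 under a chiral Lewis acid, giving the cis-fused adduct A3.
- Merits: it is convergent, both components are cheap, the C6 and C9 oxygens are present from the start as carbonyls, the C8 methyl is in place, and quaternary C10 forms in the cycloaddition. In convergence and early oxygenation it is better than the chosen linear plan.
- Weak points: the diene terminus C4 carries two methyl groups, one of them cis, which disfavours the s-cis conformer and creates two quaternary carbons in one step. Enantioselective catalysis on so hindered a pair is not assured. A3 is cis-fused and must be epimerised at C5, and the C2 oxygen must be removed. Most seriously, the side chain must add to the C9 carbonyl from the β face, syn to the angular methyl, against the steric bias.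
- Comparison: the chosen plan places C11 on C9 before the ring exists and lets the facial bias work for it; it pays with linearity.

**Alternative 3:** The C6–O and C9–O bonds are cut, and the singlet-oxygen cycloaddition becomes the defining step, with the decalin taken from the chiral pool. (+)-Sclareolide A8 would be reduced, silylated and dehydrated to the 8-ene, then converted into the diene silyl ether A7. Singlet oxygen adds to A7 from the α face to give the endoperoxide A6.
- Merits: the absolute configuration is bought rather than made, every step is of a known type, and a silyl ether survives dissolving metal, so the C12 oxygen stays differentiated through the reduction. In reliability and in the handling of C12 it is better than the chosen plan, and its length from A8 to A7 is comparable to steps 1–7.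
- Weak points: it depends on one natural feedstock (one enantiomeric series, fixed ring A), and the 8-ene rests on the regiochemistry of dehydrating a tertiary alcohol.
- Comparison: the chosen plan uses the same cycloaddition (step 8, via **14**) and differs only in how the rings are made. What it has to set against this road is independence from the feedstock, either enantiomer by choice of the acid, and an alkene position fixed by a carbon–silicon bond rather than by an elimination.

Key step: step 4

Assumptions:
- The (R)-configured binaphthol acid is taken to induce the (5S,10S) sense, as with homofarnesyl-type polyenes; the (S)-acid is used if the sense proves opposite.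
- Labdane numbering is used throughout, also for open-chain compounds; "8βH" means H-8 is β and the C17 methyl is α (equatorial).

## Route

Step 1
Reactants: 1 1-(trimethylsilyl)propyne; 2 geranyl bromide
Product: 4 [(5E)-6,10-dimethylundeca-5,9-dien-1-yn-1-yl]trimethylsilane, via lithiated silylpropyne 3 (not isolated)
Conditions: n-BuLi, THF, −78 to −20 °C; then 2, −78 °C to rt
Reagents that add atoms: none
Why: Propargylic lithiation of 1 gives the silyl-stabilised anion 3, which displaces primary allylic bromides at its propargylic carbon without allylic transposition (SN2 alkylation), so the (E)-alkene of 2 is carried over unchanged.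

Step 2
Reactants: 4 [(5E)-6,10-dimethylundeca-5,9-dien-1-yn-1-yl]trimethylsilane; 5 ethylene oxide
Product: 7 (3Z,7E)-4,8,12-trimethyl-3-(trimethylsilyl)trideca-3,7,11-trien-1-ol, via alkenylmagnesium bromide 6 (not isolated)
Conditions: MeMgBr (3 equiv), Ni(acac)2 (10 mol %), AlMe3 (10 mol %), THF, rt; then CuI (10 mol %), 5, −30 to 0 °C; aq. NH4Cl
Reagents that add atoms: methylmagnesium bromide C[Mg]Br
Why: Nickel-catalysed syn methylmagnesiation of a 1-silylalkyne puts methyl on the carbon remote from silicon (C8) and magnesium on the silyl-bearing carbon (C9); copper-catalysed opening of ethylene oxide by 6 then forms C9–C11 with retention, so methyl and the hydroxyethyl arm end cis and silicon cis to C7 (Z). 6 is trapped promptly because α-silyl alkenylmagnesium reagents isomerise on standing.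

Step 3
Reactants: 7 (3Z,7E)-4,8,12-trimethyl-3-(trimethylsilyl)trideca-3,7,11-trien-1-ol
Product: 8 (3Z,7E)-4,8,12-trimethyl-3-(trimethylsilyl)trideca-3,7,11-trien-1-yl pivalate
Conditions: PivCl, pyridine, DMAP (cat.), CH2Cl2, 0 °C to rt
Reagents that add atoms: pivaloyl chloride CC(C)(C)C(Cl)=O
Why: DMAP-catalysed acylation of the primary alcohol; the pivalate has no α-hydrogen for the amide base of step 6 and is a poor internal nucleophile in step 4.

Step 4
Reactants: 8 (3Z,7E)-4,8,12-trimethyl-3-(trimethylsilyl)trideca-3,7,11-trien-1-yl pivalate
Product: 9 13,14,15,16-tetranorlabd-8-en-12-yl pivalate {2-[(4aS,8aS)-2,5,5,8a-tetramethyl-3,4,4a,5,6,7,8,8a-octahydronaphthalen-1-yl]ethyl pivalate}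
Conditions: (R)-2-(2-fluorobenzyloxy)-2'-hydroxy-1,1'-binaphthyl·SnCl4 (2 equiv), toluene, −78 °C; aq. NaHCO3
Reagents that add atoms: none
Why: Proposed new method: the SnCl4-bound chiral binaphthol is expected to protonate C3 of the terminal isopropylidene enantioselectively, after which C5 of the (E)-C5=C10 alkene attacks the C4 cation and the silyl-bearing C9 attacks the C10 cation, the tertiary β-silyl cation at C8 then losing silicon to chloride to leave only the C8=C9 alkene; the closest known reaction types are the Lewis-acid-assisted chiral Brønsted acid cyclisation of homofarnesyl-type polyenes and the vinylsilane-terminated cation–olefin cyclisation, which have not been run as one cascade. Ring A closes 6-endo-trig (C4–C5) and ring B closes 6-endo-trig (C9–C10), both through a chair–chair fold. C5 and C10 are set together: their trans relationship follows from anti addition across the (E)-alkene, and their absolute sense from the face of C3 that the chiral acid protonates. The step needs initiation at the terminal alkene, which its low steric demand and the bulk of the acid should secure over the internal alkene and the hindered tetrasubstituted vinylsilane. It needs ipso attack at C9, which the 5-exo mode (five-membered ring, α-silyl cation) cannot rival. It needs a single alkene isomer, which loss of silicon from an axial C–Si bond parallel to the empty orbital at C8 secures. The pivalate carbonyl could reach C8 only through a seven-membered ring, so ether formation at C8 is not expected.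

Step 5
Reactants: 9 13,14,15,16-tetranorlabd-8-en-12-yl pivalate
Product: 10 7-oxo-13,14,15,16-tetranorlabd-8-en-12-yl pivalate
Conditions: CrO3, 3,5-dimethylpyrazole, CH2Cl2, −20 °C
Reagents that add atoms: chromium trioxide O=[Cr](=O)=O
Why: Chromium-mediated allylic oxidation of 8-ene labdanes and drimanes takes the ring methylene C7, whose axial C–H bond is aligned with the π system, in preference to the C17 methyl and the C11 methylene next to quaternary C10; the ester is inert.

Step 6
Reactants: 10 7-oxo-13,14,15,16-tetranorlabd-8-en-12-yl pivalate
Product: 12 7-(trifluoromethylsulfonyloxy)-13,14,15,16-tetranorlabda-6,8-dien-12-yl pivalate, via potassium dienolate 11 (not isolated)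
Conditions: KN(SiMe3)2, THF, −78 °C; then PhNTf2, −78 to 0 °C
Reagents that add atoms: N-phenylbis(trifluoromethanesulfonimide) O=S(=O)(N(c1ccccc1)S(=O)(=O)C(F)(F)F)C(F)(F)F
Why: Kinetic deprotonation of the enone by a hindered amide at −78 °C occurs at the α′ methylene C6 (cross-conjugated dienolate 11), and O-sulfonylation fixes the C6=C7 double bond as the enol triflate; the pivalate has no acidic hydrogen.

Step 7
Reactants: 12 7-(trifluoromethylsulfonyloxy)-13,14,15,16-tetranorlabda-6,8-dien-12-yl pivalate
Product: 13 13,14,15,16-tetranorlabda-6,8-dien-12-yl pivalate
Conditions: Pd(OAc)2 (5 mol %), PPh3, HCO2H, n-Bu3N, DMF, 60 °C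
Reagents that add atoms: none
Why: Palladium-catalysed formate reduction of an enol triflate (oxidative addition to zerovalent palladium, formate exchange, loss of CO2, reductive elimination) replaces the triflate by hydrogen with both double bonds left in place, giving the homoannular diene.

Step 8
Reactants: 13 13,14,15,16-tetranorlabda-6,8-dien-12-yl pivalate
Product: 15 9α-hydroxy-6-oxo-13,14,15,16-tetranorlabd-7-en-12-yl pivalate, via endoperoxide 14 (not isolated)
Conditions: O2, tetraphenylporphyrin (cat.), hν (visible), CH2Cl2, 0 °C; then Et3N, 0 °C to rt
Reagents that add atoms: dioxygen O=O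
Why: Singlet oxygen adds [4+2] to the s-cis diene from the α face, the β face being covered by the axial C10 and 4β methyl groups, which sets C6 and C9 with both oxygens α; Kornblum–DeLaMare fragmentation by the amine then removes H-6, the only hydrogen on a peroxide-bearing carbon, giving the C6 ketone and the tertiary 9α-hydroxyl.

Step 9
Reactants: 15 9α-hydroxy-6-oxo-13,14,15,16-tetranorlabd-7-en-12-yl pivalate
Product: 16 13,14,15,16-tetranor-8βH-labdane-6α,9α,12-triol
Conditions: Li (excess), NH3(l)/THF, t-BuOH, −78 to −33 °C; then MeOH; NH4Cl
Reagents that add atoms: none
Why: Dissolving-metal reduction: the enone takes up two electrons and C8 is protonated axially from the β face, so the C17 methyl becomes equatorial (8β-H); once methanol protonates the enolate, the C6 ketone is reduced under thermodynamic control to the equatorial 6α-alcohol, and the pivalate is cleaved reductively in the same pot. The tertiary hydroxyl, largely an alkoxide in this basic medium, is a poor leaving group and should stay.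

Step 10
Reactants: 16 13,14,15,16-tetranor-8βH-labdane-6α,9α,12-triol
Product: 17 12-iodo-13,14,15,16-tetranor-8βH-labdane-6α,9α-diol
Conditions: I2, PPh3, imidazole, THF, 0 °C
Reagents that add atoms: iodine [I][I]
Why: Appel-type iodination converts the unhindered primary alcohol through its alkoxyphosphonium salt, while the secondary 6α-hydroxyl beside the C4 gem-dimethyl group and the tertiary 9α-hydroxyl react far more slowly at 0 °C.

Step 11
Reactants: 18 α-bromo-γ-butyrolactone (racemic)
Product: 19 3-(phenylsulfanyl)oxolan-2-one (racemic)
Conditions: PhSH, Et3N, CH2Cl2, 0 °C to rt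
Reagents that add atoms: thiophenol Sc1ccccc1
Why: SN2 displacement of the activated α-bromide by thiolate is the standard preparation of α-sulfenyl lactones.

Step 12
Reactants: 17 12-iodo-13,14,15,16-tetranor-8βH-labdane-6α,9α-diol; 19 3-(phenylsulfanyl)oxolan-2-one
Product: 21 6α,9α-dihydroxy-13-(phenylsulfanyl)-8βH-labdan-16,15-olide (both C13 epimers), via sodium enolate 20 (not isolated)
Conditions: 19 (2 equiv), NaH (1.9 equiv), DMF, 0 °C; then 17, 0 °C to rt
Reagents that add atoms: none
Why: The sulfur-stabilised lactone enolate 20 is a soft carbon nucleophile that alkylates primary iodides at carbon (SN2), forming C12–C13; the hydroxyl groups are far less acidic than 19 and stay protonated when no excess NaH is present. Both C13 epimers are carried on because this centre is destroyed in step 13.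

Step 13
Reactants: 21 6α,9α-dihydroxy-13-(phenylsulfanyl)-8βH-labdan-16,15-olide
Product: 23 6α,9α-dihydroxy-8βH-labd-13-en-16,15-olide, via sulfoxide 22 (not isolated)
Conditions: mCPBA (1 equiv), CH2Cl2, −78 °C; then CaCO3, toluene, 110 °C
Reagents that add atoms: none
Why: Sulfide oxidation followed by thermal syn elimination of benzenesulfenic acid; in α-alkyl-α-sulfinyl γ-lactones the elimination runs mainly toward the ring methylene, giving the endocyclic α-substituted butenolide (C13=C14). Nothing else in 21 is attacked by one equivalent of peracid at −78 °C.

Step 14
Reactants: 23 6α,9α-dihydroxy-8βH-labd-13-en-16,15-olide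
Product: 24 6α-acetoxy-9α-hydroxy-8βH-labd-13-en-16,15-olide (CNP0205088.2)
Conditions: Ac2O, pyridine, DMAP (cat.), CH2Cl2, rt
Reagents that add atoms: acetic anhydride CC(=O)OC(C)=O
Why: DMAP-catalysed acylation esterifies the secondary equatorial 6α-hydroxyl, while the tertiary 9α-hydroxyl next to quaternary C10 does not react under these conditions; the butenolide tolerates the weakly basic medium.

## Compound list

1 | 1-(trimethylsilyl)propyne | CC#C[Si](C)(C)C | starting material
2 | geranyl bromide | CC(C)=CCC/C(C)=C/CBr | starting material
3 | [3-(trimethylsilyl)prop-2-yn-1-yl]lithium | [Li]CC#C[Si](C)(C)C | intermediate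
4 | [(5E)-6,10-dimethylundeca-5,9-dien-1-yn-1-yl]trimethylsilane | CC(C)=CCC/C(C)=C/CCC#C[Si](C)(C)C | intermediate
5 | ethylene oxide | C1CO1 | starting material
6 | [(1Z,5E)-2,6,10-trimethyl-1-(trimethylsilyl)undeca-1,5,9-trien-1-yl]magnesium bromide | CC(C)=CCC/C(C)=C/CC/C(C)=C(\[Si](C)(C)C)[Mg]Br | intermediate
7 | (3Z,7E)-4,8,12-trimethyl-3-(trimethylsilyl)trideca-3,7,11-trien-1-ol | CC(C)=CCC/C(C)=C/CC/C(C)=C(\[Si](C)(C)C)CCO | intermediate
8 | (3Z,7E)-4,8,12-trimethyl-3-(trimethylsilyl)trideca-3,7,11-trien-1-yl pivalate | CC(C)=CCC/C(C)=C/CC/C(C)=C(\[Si](C)(C)C)CCOC(=O)C(C)(C)C | intermediate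
9 | 13,14,15,16-tetranorlabd-8-en-12-yl pivalate (5α-H, 10β-methyl) | C1CC(C)=C(CCOC(=O)C(C)(C)C)[C@@]2(C)CCCC(C)(C)[C@H]12 | intermediate
10 | 7-oxo-13,14,15,16-tetranorlabd-8-en-12-yl pivalate | C1C(=O)C(C)=C(CCOC(=O)C(C)(C)C)[C@@]2(C)CCCC(C)(C)[C@H]12 | intermediate
11 | potassium 6,8-dien-7-olate of 10 | C1=C([O-])C(C)=C(CCOC(=O)C(C)(C)C)[C@@]2(C)CCCC(C)(C)[C@H]12.[K+] | intermediate
12 | 7-(trifluoromethylsulfonyloxy)-13,14,15,16-tetranorlabda-6,8-dien-12-yl pivalate | C1=C(OS(=O)(=O)C(F)(F)F)C(C)=C(CCOC(=O)C(C)(C)C)[C@@]2(C)CCCC(C)(C)[C@H]12 | intermediate
13 | 13,14,15,16-tetranorlabda-6,8-dien-12-yl pivalate | C1=CC(C)=C(CCOC(=O)C(C)(C)C)[C@@]2(C)CCCC(C)(C)[C@H]12 | intermediate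
14 | 6α,9α-epidioxy-13,14,15,16-tetranorlabd-7-en-12-yl pivalate | O3[C@H]1C=C(C)[C@](O3)(CCOC(=O)C(C)(C)C)[C@@]2(C)CCCC(C)(C)[C@H]12 | intermediate
15 | 9α-hydroxy-6-oxo-13,14,15,16-tetranorlabd-7-en-12-yl pivalate | O=C1C=C(C)[C@](O)(CCOC(=O)C(C)(C)C)[C@@]2(C)CCCC(C)(C)[C@H]12 | intermediate
16 | 13,14,15,16-tetranor-8βH-labdane-6α,9α,12-triol | O[C@H]1C[C@@H](C)[C@](O)(CCO)[C@@]2(C)CCCC(C)(C)[C@H]12 | intermediate
17 | 12-iodo-13,14,15,16-tetranor-8βH-labdane-6α,9α-diol | O[C@H]1C[C@@H](C)[C@](O)(CCI)[C@@]2(C)CCCC(C)(C)[C@H]12 | intermediate
18 | α-bromo-γ-butyrolactone (racemic) | BrC1CCOC1=O | starting material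
19 | 3-(phenylsulfanyl)oxolan-2-one (racemic) | O=C1OCCC1Sc1ccccc1 | intermediate
20 | sodium enolate of 19 | [Na+].[O-]C1=C(Sc2ccccc2)CCO1 | intermediate
21 | 6α,9α-dihydroxy-13-(phenylsulfanyl)-8βH-labdan-16,15-olide (both C13 epimers) | O[C@H]1C[C@@H](C)[C@](O)(CCC3(Sc4ccccc4)CCOC3=O)[C@@]2(C)CCCC(C)(C)[C@H]12 | intermediate
22 | 6α,9α-dihydroxy-13-(phenylsulfinyl)-8βH-labdan-16,15-olide (epimers at C13 and sulfur) | O[C@H]1C[C@@H](C)[C@](O)(CCC3(S(=O)c4ccccc4)CCOC3=O)[C@@]2(C)CCCC(C)(C)[C@H]12 | intermediate
23 | 6α,9α-dihydroxy-8βH-labd-13-en-16,15-olide | O[C@H]1C[C@@H](C)[C@](O)(CCC3=CCOC3=O)[C@@]2(C)CCCC(C)(C)[C@H]12 | intermediate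
24 | 6α-acetoxy-9α-hydroxy-8βH-labd-13-en-16,15-olide (CNP0205088.2) | CC(=O)O[C@H]1C[C@@H](C)[C@](O)(CCC2=CCOC2=O)[C@@]2(C)CCCC(C)(C)[C@H]12 | target

## Step count and least certain steps

Total: 14 steps. Longest linear sequence: 13 steps (steps 1–10 and 12–14); step 11 prepares the lactone partner.

**Step 4 (key step, new combination).** Four things may go wrong. The acid may protonate the vinylsilane at C9 and remove silicon before the cascade starts. The cascade may stop after ring A by proton loss from the C10 cation. The ester oxygen may capture the C8 cation. The facial discrimination in the initiating protonation may be too low.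

The fallback uses known reactions only. It keeps a chiral-acid polyene cyclisation as the ring-forming event but gives up the silicon terminator. It sets out from **4**:
- K2CO3 in methanol removes the silyl group to give (5E)-6,10-dimethylundeca-5,9-dien-1-yne F1.
- Zirconium-catalysed methylalumination (AlMe3, Cp2ZrCl2), conversion to the alanate with n-BuLi and opening of ethylene oxide give (3E,7E)-4,8,12-trimethyltrideca-3,7,11-trien-1-ol F2.
- Oxidation with CrO3/H2SO4 in acetone at 0 °C gives (3E,7E)-4,8,12-trimethyltrideca-3,7,11-trienoic acid F3.
- The same binaphthol·SnCl4 acid cyclises F3, with the carboxyl group as terminator, to (+)-sclareolide F4.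
- LiAlH4 gives 13,14,15,16-tetranorlabdane-8α,12-diol F5.
- PivCl/pyridine acylates the primary hydroxyl to give 8α-hydroxy-13,14,15,16-tetranorlabdan-12-yl pivalate F6.
- PPh3/I2 dehydrates the tertiary alcohol toward the most substituted alkene and returns to the route at **9**.

The alkene position then rests on the dehydration regiochemistry rather than on silicon.

**Step 2.** The syn adduct **6** may lose its configuration before it is trapped. The hindered alkenylmagnesium may open the epoxide slowly, and halohydrin formation from magnesium halide may compete. Both geometrical isomers of **8** should converge on **9**, since C9 ends as an alkene carbon; the wrong isomer is expected only to cyclise less cleanly.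

The fallback forms the C9–C11 bond by cross-coupling instead of epoxide opening. It sets out from **4**:
- The methylmagnesiation mixture is quenched with iodine at −78 °C to give [(1E,5E)-1-iodo-2,6,10-trimethylundeca-1,5,9-trien-1-yl]trimethylsilane F7, which can be freed of its isomer.
- Negishi coupling with CH2=CHZnBr and Pd(PPh3)4 gives [(3Z,7E)-4,8,12-trimethyltrideca-1,3,7,11-tetraen-3-yl]trimethylsilane F8.
- 9-BBN hydroboration of the monosubstituted alkene and oxidation (NaOH, H2O2) return to the route at **7**.

**Step 9.** The carbanion at C8 may expel the C9 oxygen (reductive loss of the tertiary hydroxyl). C8 may be protonated from the α face. The ketone may be reduced incompletely.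

The fallback avoids the enone and the dissolving metal. It sets out from **13**:
- Photooxygenation as in step 8, but with thiourea in methanol in place of the amine, reduces the peroxide bond to give 6α,9α-dihydroxy-13,14,15,16-tetranorlabd-7-en-12-yl pivalate F9, in which C6 already has its final configuration.
- Hydrogen-atom-transfer hydrogenation (Mn(dpm)3, PhSiH3, t-BuOOH, i-PrOH), which tends toward the thermodynamic epimer, gives 6α,9α-dihydroxy-13,14,15,16-tetranor-8βH-labdan-12-yl pivalate F10.
- LiAlH4 cleaves the ester and returns to the route at **16**.

**Step 13.** The sulfoxide may eliminate toward C12 and give the exocyclic alkylidene lactone, or undergo Pummerer-type side reactions on heating.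

The fallback builds the butenolide by ring-closing metathesis. It sets out from **17**:
- Alkylation of the sodium salt of allyl 2-(diethoxyphosphoryl)acetate (NaH, DMF) gives allyl 13-(diethoxyphosphoryl)-6α,9α-dihydroxy-14,15-dinor-8βH-labdan-16-oate F11.
- Horner–Wadsworth–Emmons methylenation with aqueous formaldehyde and K2CO3 gives allyl 6α,9α-dihydroxy-15-nor-8βH-labd-13(14)-en-16-oate F12.
- Ring-closing metathesis with the second-generation Grubbs catalyst (H2IMes)(PCy3)Cl2Ru=CHPh in toluene at 80 °C returns to the route at **23**.

## Further compounds

F1 | step 4 | (5E)-6,10-dimethylundeca-5,9-dien-1-yne | CC(C)=CCC/C(C)=C/CCC#C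
F2 | step 4 | (3E,7E)-4,8,12-trimethyltrideca-3,7,11-trien-1-ol | CC(C)=CCC/C(C)=C/CC/C(C)=C/CCO
F3 | step 4 | (3E,7E)-4,8,12-trimethyltrideca-3,7,11-trienoic acid | CC(C)=CCC/C(C)=C/CC/C(C)=C/CC(O)=O
F4 | step 4 | (+)-sclareolide (13,14,15,16-tetranorlabdan-12,8α-olide) | C1C[C@@](C)(OC(=O)C3)[C@H]3[C@@]2(C)CCCC(C)(C)[C@H]12
F5 | step 4 | 13,14,15,16-tetranorlabdane-8α,12-diol | C1C[C@@](C)(O)[C@H](CCO)[C@@]2(C)CCCC(C)(C)[C@H]12
F6 | step 4 | 8α-hydroxy-13,14,15,16-tetranorlabdan-12-yl pivalate | C1C[C@@](C)(O)[C@H](CCOC(=O)C(C)(C)C)[C@@]2(C)CCCC(C)(C)[C@H]12
F7 | step 2 | [(1E,5E)-1-iodo-2,6,10-trimethylundeca-1,5,9-trien-1-yl]trimethylsilane | CC(C)=CCC/C(C)=C/CC/C(C)=C(\[Si](C)(C)C)I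
F8 | step 2 | [(3Z,7E)-4,8,12-trimethyltrideca-1,3,7,11-tetraen-3-yl]trimethylsilane | CC(C)=CCC/C(C)=C/CC/C(C)=C(\[Si](C)(C)C)C=C
F9 | step 9 | 6α,9α-dihydroxy-13,14,15,16-tetranorlabd-7-en-12-yl pivalate | O[C@H]1C=C(C)[C@](O)(CCOC(=O)C(C)(C)C)[C@@]2(C)CCCC(C)(C)[C@H]12
F10 | step 9 | 6α,9α-dihydroxy-13,14,15,16-tetranor-8βH-labdan-12-yl pivalate | O[C@H]1C[C@@H](C)[C@](O)(CCOC(=O)C(C)(C)C)[C@@]2(C)CCCC(C)(C)[C@H]12
F11 | step 13 | allyl 13-(diethoxyphosphoryl)-6α,9α-dihydroxy-14,15-dinor-8βH-labdan-16-oate (both C13 epimers) | O[C@H]1C[C@@H](C)[C@](O)(CCC(P(=O)(OCC)OCC)C(=O)OCC=C)[C@@]2(C)CCCC(C)(C)[C@H]12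
F12 | step 13 | allyl 6α,9α-dihydroxy-15-nor-8βH-labd-13(14)-en-16-oate | O[C@H]1C[C@@H](C)[C@](O)(CCC(=C)C(=O)OCC=C)[C@@]2(C)CCCC(C)(C)[C@H]12
A1 | alternative 1 | 6α-acetoxy-14,15-dinorlabdan-16,9α-olide (8α-methyl) | CC(=O)O[C@H]1C[C@@H](C)[C@](OC3=O)(CCC3)[C@@]2(C)CCCC(C)(C)[C@H]12
A2 | alternative 1 | 6α-acetoxy-14,15-dinorlabd-8-en-16-oic acid | CC(=O)O[C@H]1CC(C)=C(CCCC(O)=O)[C@@]2(C)CCCC(C)(C)[C@H]12
A3 | alternative 2 | cis-fused adduct, 2-(tert-butyldimethylsilyloxy)-4,4,8,10-tetramethyloctalin-2,7-diene-6,9-dione (labdane numbering) | O=C1C=C(C)C(=O)[C@@]2(C)CC(O[Si](C)(C)C(C)(C)C)=CC(C)(C)[C@@H]12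
A4 | alternative 2 | 2,6-dimethyl-1,4-benzoquinone | CC1=CC(=O)C=C(C)C1=O
A5 | alternative 2 | 2-(tert-butyldimethylsilyloxy)-4-methylpenta-1,3-diene | C=C(O[Si](C)(C)C(C)(C)C)C=C(C)C
A6 | alternative 3 | 6α,9α-epidioxy-13,14,15,16-tetranorlabd-7-en-12-yl tert-butyldimethylsilyl ether | O3[C@H]1C=C(C)[C@](O3)(CCO[Si](C)(C)C(C)(C)C)[C@@]2(C)CCCC(C)(C)[C@H]12
A7 | alternative 3 | 13,14,15,16-tetranorlabda-6,8-dien-12-yl tert-butyldimethylsilyl ether | C1=CC(C)=C(CCO[Si](C)(C)C(C)(C)C)[C@@]2(C)CCCC(C)(C)[C@H]12
A8 | alternative 3 | (+)-sclareolide | C1C[C@@](C)(OC(=O)C3)[C@H]3[C@@]2(C)CCCC(C)(C)[C@H]12
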